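**Retrosynthetic overview**

1. Feature: in the octalin the C8′=C8a′ alkene flanks C1′ (CHMe), which sits next to the quaternary C2′, with C4a′ (ring-fusion CH) and C5′ (CMe2) on ring B. An (E)-ethylidene group on ring B leaves exactly this pattern when its CH carbon (C1′) adds to an electrophilic C2′ and C8′ loses a proton. The C1′–C2′ bond, ring A, C1′, C2′ and the alkene therefore come from one anodic cyclisation of ketene dithioacetal 15 to orthothioester 16.
2. 15 comes from 3-methylcyclohexenone (ring B). C4a′ and the (E)-ethylidene group are set together by a Johnson–Claisen rearrangement of the CBS-derived allylic alcohol 6. The tether is finished with methyl propanoate and an aluminium dithiolate.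
3. The dithiane carbon of 16 becomes C8 of the bicycle: 16 → aldehyde 19 → enol ether 20. The oxolane ring (C1, C8, C5, C6, O7) is closed by a bromoacetal radical cyclisation with the (R)-hydroxy-enoate 27, which brings C6 and sets C5.
4. The lactone ring (C1–O2–C3–C4–C5–C8) is closed last by acid from dihydrofuran 30, which sets C8 and C1.
5. Ring order: B (starting material), A (step 9), oxolane (step 18), lactone (step 20).

Key step: step 9

Remark: primed locants are those of the octalin (C1′–C8a′); unprimed locants are those of 2,7-dioxabicyclo[3.2.1]octan-3-one (C1 acetal, C5, C6 ester-bearing, C8 octalin-bearing); (3R)-3-hydroxyoxolan-2-one is taken as the commercial chiral source of C6.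

**Route**

Step 1
Reactants: 1 3-methylcyclohex-2-en-1-one
Product: 3 3,3-dimethylcyclohex-1-en-1-yl trifluoromethanesulfonate, via lithium 3,3-dimethylcyclohex-1-en-1-olate 2 (not isolated)
Conditions: Me2CuLi, Et2O, 0 °C; then PhNTf2, THF, 0 °C to rt
Reagents that add atoms: lithium dimethylcuprate, [Li+].C[Cu-]C; N-phenylbis(trifluoromethanesulfonimide), O=S(=O)(N(c1ccccc1)S(=O)(=O)C(F)(F)F)C(F)(F)F
Why: Cuprate 1,4-addition to the β-methyl enone gives the enolate regiospecifically on the side of the new gem-dimethyl carbon, and O-sulfonylation fixes that double-bond position (conjugate addition with enolate trapping as the enol triflate).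

Step 2
Reactants: 3 3,3-dimethylcyclohex-1-en-1-yl trifluoromethanesulfonate
Product: 5 1-(3,3-dimethylcyclohex-1-en-1-yl)ethan-1-one, via 1-(1-ethoxyethenyl)-3,3-dimethylcyclohex-1-ene 4 (not isolated)
Conditions: CH2=C(OEt)SnBu3, Pd(PPh3)4 (5 mol %), LiCl, THF, 65 °C; then 1 M HCl, rt
Reagents that add atoms: tributyl(1-ethoxyethenyl)stannane, C=C(OCC)[Sn](CCCC)(CCCC)CCCC; water, O
Why: Stille coupling of the enol triflate with the 1-ethoxyvinyl stannane followed by acid hydrolysis of the dienyl ether is a standard conversion of a vinyl triflate into the conjugated methyl ketone.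

Step 3
Reactants: 5 1-(3,3-dimethylcyclohex-1-en-1-yl)ethan-1-one
Product: 6 (1R)-1-(3,3-dimethylcyclohex-1-en-1-yl)ethan-1-ol
Conditions: (S)-1-methyl-3,3-diphenyltetrahydro-1H,3H-pyrrolo[1,2-c][1,3,2]oxazaborole (the (S)-methyl CBS oxazaborolidine, 10 mol %), BH3·SMe2, THF, −20 °C; aq. NH4Cl
Reagents that add atoms: none
Why: Corey–Bakshi–Shibata reduction, in which the alkenyl group acts as the large substituent as an aryl group does, so the (S)-catalyst should deliver hydride to give the (R)-carbinol.

Step 4
Reactants: 6 (1R)-1-(3,3-dimethylcyclohex-1-en-1-yl)ethan-1-ol; 7 1,1,1-triethoxyethane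
Product: 9 ethyl 2-[(1S,2E)-2-ethylidene-6,6-dimethylcyclohexyl]acetate, via ketene acetal 1-[(1R)-1-(1-ethoxyethenyloxy)ethyl]-3,3-dimethylcyclohex-1-ene 8 (not isolated)
Conditions: 7 (6 equiv), EtCO2H (cat.), 140 °C, EtOH distilled off
Reagents that add atoms: none
Why: Johnson–Claisen rearrangement through a chair in which the carbinol methyl is equatorial (an axial methyl would clash with the ethoxy group), which gives the (E)-ethylidene group and transfers the carbinol configuration suprafacially to the ring carbon, so that the later C4a′ is set as S.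

Step 5
Reactants: 9 ethyl 2-[(1S,2E)-2-ethylidene-6,6-dimethylcyclohexyl]acetate
Product: 10 2-[(1S,2E)-2-ethylidene-6,6-dimethylcyclohexyl]ethan-1-ol
Conditions: LiAlH4, THF, 0 °C; aq. work-up
Reagents that add atoms: none
Why: Hydride reduction of the ester to the primary alcohol leaves the isolated alkene and the stereocentre untouched.

Step 6
Reactants: 10 2-[(1S,2E)-2-ethylidene-6,6-dimethylcyclohexyl]ethan-1-ol
Product: 11 (2S,3E)-3-ethylidene-2-(2-iodoethyl)-1,1-dimethylcyclohexane
Conditions: I2, PPh3, imidazole, CH2Cl2, 0 °C to rt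
Reagents that add atoms: iodine, II
Why: Appel-type iodination of an unhindered primary alcohol under buffered conditions that do not touch the trisubstituted alkene.

Step 7
Reactants: 11 (2S,3E)-3-ethylidene-2-(2-iodoethyl)-1,1-dimethylcyclohexane; 12 methyl propanoate
Product: 14 methyl 4-[(1S,2E)-2-ethylidene-6,6-dimethylcyclohexyl]-2-methylbutanoate (both C2 epimers), via lithium 1-methoxyprop-1-en-1-olate 13 (not isolated)
Conditions: 12, LiN(iPr)2, THF, −78 °C; then 11, DMPU, −78 to −20 °C
Reagents that add atoms: none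
Why: SN2 alkylation of the lithium ester enolate by the unhindered primary iodide; the new α-centre forms as a mixture, which does not matter because it becomes sp2 in step 8.

Step 8
Reactants: 14 methyl 4-[(1S,2E)-2-ethylidene-6,6-dimethylcyclohexyl]-2-methylbutanoate
Product: 15 2-{4-[(1S,2E)-2-ethylidene-6,6-dimethylcyclohexyl]butan-2-ylidene}-1,3-dithiane
Conditions: Me2AlS(CH2)3SAlMe2 (from AlMe3 and HS(CH2)3SH), CH2Cl2, 0 °C to rt; aq. work-up
Reagents that add atoms: propane-1,3-dithiol, SCCCS
Why: The bis(dimethylaluminium) dithiolate converts an ester with an α-hydrogen directly into the ketene dithioacetal (thiolate addition, loss of methoxide, Al–O elimination), a known ester-to-ketene-dithioacetal transformation.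

Step 9
Reactants: 15 2-{4-[(1S,2E)-2-ethylidene-6,6-dimethylcyclohexyl]butan-2-ylidene}-1,3-dithiane
Product: 16 2-methoxy-2-[(1R,2R,4aS)-1,2,5,5-tetramethyl-1,2,3,4,4a,5,6,7-octahydronaphthalen-2-yl]-1,3-dithiane
Conditions: reticulated vitreous carbon anode, Pt cathode, undivided cell, constant current (8 mA, 2.2 F/mol), LiClO4 (0.1 M), 2,6-lutidine (6 equiv), MeOH/THF 3:7, rt
Reagents that add atoms: methanol, CO
Why: Anodic olefin coupling (oxidative radical-cation cyclisation): the ketene dithioacetal is oxidised at a lower potential than either trisubstituted alkene, its radical cation is attacked at C2′ by the ethylidene carbon C1′, and the dithio-stabilised radical loses a second electron and takes up methanol while 2,6-lutidine removes a proton from C8′ of the tertiary C8a′ cation. Ring A is closed in a 6-exo mode with respect to the dithianylidene bond (endo with respect to the ethylidene) through a chair in which the tether from C4a′ is axial on ring B. C1′ is controlled by the (E)-ethylidene geometry, because C2′ can reach only the alkene face that carries the tether, which leaves the C1′ methyl equatorial and trans to H-4a′. C2′ is controlled by allylic 1,3-strain, which keeps the dithianylidene carbon anti to C4′ and so equatorial, with the C2′ methyl axial and cis to the C1′ methyl. The step needs chemoselective oxidation (secured by the two sulfur donors), ring closure before solvent capture of the radical cation (secured by the six-membered tether), and proton loss toward C8′ and not C4a′ or C1′ (favoured because the hindered base reaches only the unhindered methylene hydrogens).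

Step 10
Reactants: 16 2-methoxy-2-[(1R,2R,4aS)-1,2,5,5-tetramethyl-1,2,3,4,4a,5,6,7-octahydronaphthalen-2-yl]-1,3-dithiane
Product: 17 S-(3-sulfanylpropyl) (1R,2R,4aS)-1,2,5,5-tetramethyl-1,2,3,4,4a,5,6,7-octahydronaphthalene-2-carbothioate
Conditions: TsOH·H2O (cat.), THF/H2O 4:1, rt
Reagents that add atoms: water, O
Why: Acid-catalysed hydrolysis of the S,S,O-orthoester: loss of methanol gives the dithianylium ion, water adds and the hemithioorthoester opens to the thiol ester.

Step 11
Reactants: 17 S-(3-sulfanylpropyl) (1R,2R,4aS)-1,2,5,5-tetramethyl-1,2,3,4,4a,5,6,7-octahydronaphthalene-2-carbothioate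
Product: 18 [(1R,2R,4aS)-1,2,5,5-tetramethyl-1,2,3,4,4a,5,6,7-octahydronaphthalen-2-yl]methanol
Conditions: LiAlH4, THF, 0 °C to rt; aq. work-up
Reagents that add atoms: none
Why: LiAlH4 reduces the thiol ester to the neopentyl primary alcohol and releases the dithiol; the alkene and the three stereocentres are not affected.

Step 12
Reactants: 18 [(1R,2R,4aS)-1,2,5,5-tetramethyl-1,2,3,4,4a,5,6,7-octahydronaphthalen-2-yl]methanol
Product: 19 (1R,2R,4aS)-1,2,5,5-tetramethyl-1,2,3,4,4a,5,6,7-octahydronaphthalene-2-carbaldehyde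
Conditions: Dess–Martin periodinane, CH2Cl2, rt
Reagents that add atoms: none
Why: Dess–Martin oxidation of the primary alcohol; the aldehyde has no α-hydrogen and cannot epimerise.

Step 13
Reactants: 19 (1R,2R,4aS)-1,2,5,5-tetramethyl-1,2,3,4,4a,5,6,7-octahydronaphthalene-2-carbaldehyde
Product: 20 (1S,2R,4aS)-2-(2-methoxyethenyl)-1,2,5,5-tetramethyl-1,2,3,4,4a,5,6,7-octahydronaphthalene (E/Z mixture)
Conditions: Ph3P(CH2OMe)Cl, KN(SiMe3)2, THF, 0 °C; then 19, 0 °C to rt
Reagents that add atoms: (methoxymethyl)triphenylphosphonium chloride, [Cl-].COC[P+](c1ccccc1)(c1ccccc1)c1ccccc1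
Why: Wittig methoxymethylenation, which works on α-quaternary aldehydes with the unstabilised ylide; the E/Z ratio is irrelevant because the geometry is lost in step 17.

Step 14
Reactants: 21 (3R)-3-hydroxyoxolan-2-one
Product: 23 methyl (2R)-2-hydroxy-4-(phenylselanyl)butanoate, via sodium (2R)-2-hydroxy-4-(phenylselanyl)butanoate 22 (not isolated)
Conditions: PhSeSePh, NaBH4, DMF, rt; then 21, 110 °C; then MeI, rt
Reagents that add atoms: diphenyl diselenide, c1ccccc1[Se][Se]c1ccccc1; iodomethane, CI
Why: The soft selenolate opens the γ-lactone by SN2 attack at the O-CH2 carbon, away from the stereocentre, and the carboxylate is alkylated in the same flask (selenolate lactone opening).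

Step 15
Reactants: 23 methyl (2R)-2-hydroxy-4-(phenylselanyl)butanoate
Product: 25 methyl (2R)-2-hydroxybut-3-enoate, via methyl (2R)-2-hydroxy-4-(phenylseleninyl)butanoate 24 (not isolated)
Conditions: H2O2 (30 % aq), CH2Cl2, 0 °C; then toluene, 90 °C
Reagents that add atoms: none
Why: Selenoxide syn-elimination toward the only β-CH2 gives the terminal alkene without base, so the α-hydroxy ester centre is not touched.

Step 16
Reactants: 25 methyl (2R)-2-hydroxybut-3-enoate; 26 tert-butyl prop-2-enoate
Product: 27 1-tert-butyl 5-methyl (2E,4R)-4-hydroxypent-2-enedioate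
Conditions: second-generation Hoveyda–Grubbs catalyst RuCl2(H2IMes)(=CH–C6H4-2-OiPr) (5 mol %), 26 (4 equiv), CH2Cl2, 40 °C
Reagents that add atoms: none
Why: Olefin cross-metathesis of the allylic alcohol with an excess of the slowly dimerising acrylate should give the (E)-enoate with loss of ethene.

Step 17
Reactants: 20 (1S,2R,4aS)-2-(2-methoxyethenyl)-1,2,5,5-tetramethyl-1,2,3,4,4a,5,6,7-octahydronaphthalene; 27 1-tert-butyl 5-methyl (2E,4R)-4-hydroxypent-2-enedioate
Product: 28 1-tert-butyl 5-methyl (2E,4R)-4-{2-bromo-1-methoxy-2-[(1R,2R,4aS)-1,2,5,5-tetramethyl-1,2,3,4,4a,5,6,7-octahydronaphthalen-2-yl]ethoxy}pent-2-enedioate (mixture at the acetal and bromide carbons)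
Conditions: NBS, 27 (2 equiv), CH2Cl2, −40 to 0 °C
Reagents that add atoms: N-bromosuccinimide, O=C1CCC(=O)N1Br
Why: Bromoacetalisation (first half of the Ueno–Stork sequence): NBS attacks the electron-rich enol ether far faster than the hindered ring alkene and alcohol 27 captures the oxocarbenium ion; the two new centres form without control and both are reset later.

Step 18
Reactants: 28 the bromoacetal of step 17
Product: 29 methyl (2R,3R)-3-(2-tert-butoxy-2-oxoethyl)-5-methoxy-4-[(1S,2R,4aS)-1,2,5,5-tetramethyl-1,2,3,4,4a,5,6,7-octahydronaphthalen-2-yl]oxolane-2-carboxylate (epimers at C4 and C5 of the oxolane)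
Conditions: Bu3SnH (slow addition), AIBN (cat.), benzene, 80 °C
Reagents that add atoms: none
Why: Ueno–Stork 5-exo-trig radical cyclisation onto the enoate β-carbon through a chair-like transition state with the methyl ester pseudo-equatorial, which should place the new CH2CO2tBu arm (C5 of the target) trans to the ester at C6; the acetal carbon and the octalin-bearing carbon form as mixtures that converge in steps 19 and 20.

Step 19
Reactants: 29 the oxolane acetal of step 18
Product: 30 methyl (2R,3R)-3-(2-tert-butoxy-2-oxoethyl)-4-[(1R,2R,4aS)-1,2,5,5-tetramethyl-1,2,3,4,4a,5,6,7-octahydronaphthalen-2-yl]-2,3-dihydrofuran-2-carboxylate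
Conditions: TMSOTf, iPr2NEt, CH2Cl2, −20 to 0 °C
Reagents that add atoms: none
Why: Acetal-to-enol-ether elimination: TMSOTf ionises the exocyclic C–OMe bond (the ring oxygen is deactivated by the adjacent ester) and the amine removes the hydrogen on the octalin-bearing carbon, so all isomers of 29 give one dihydrofuran.

Step 20
Reactants: 30 the dihydrofuran of step 19
Product: 31 methyl (1S,5R,6R,8R)-3-oxo-8-[(1S,2R,4aS)-1,2,5,5-tetramethyl-1,2,3,4,4a,5,6,7-octahydronaphthalen-2-yl]-2,7-dioxabicyclo[3.2.1]octane-6-carboxylate (CNP0301564.1)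
Conditions: (+)-camphor-10-sulfonic acid (0.2 equiv), CH2Cl2, 0 °C to rt
Reagents that add atoms: none
Why: Acid-catalysed lactonisation onto an enol ether: reversible protonation at C8 gives the cyclic oxocarbenium ion, the tert-butyl ester carbonyl adds to C1 from the face of the arm and isobutene is lost, which fixes C1 because the bridge can form only on that face; of the two C8 epimers only the one with the octalin over the lactone bridge, away from the exo ester at C6, can close without a severe 1,3-clash, so C8 should be set by this closure.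

**Compound list**

1 | 3-methylcyclohex-2-en-1-one | CC1=CC(=O)CCC1 | starting material
2 | lithium 3,3-dimethylcyclohex-1-en-1-olate | [Li+].[O-]C1=CC(C)(C)CCC1 | intermediate
3 | 3,3-dimethylcyclohex-1-en-1-yl trifluoromethanesulfonate | CC1(C)CCCC(OS(=O)(=O)C(F)(F)F)=C1 | intermediate
4 | 1-(1-ethoxyethenyl)-3,3-dimethylcyclohex-1-ene | CCOC(=C)C1=CC(C)(C)CCC1 | intermediate
5 | 1-(3,3-dimethylcyclohex-1-en-1-yl)ethan-1-one | CC(=O)C1=CC(C)(C)CCC1 | intermediate
6 | (1R)-1-(3,3-dimethylcyclohex-1-en-1-yl)ethan-1-ol | C[C@@H](O)C1=CC(C)(C)CCC1 | intermediate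
7 | 1,1,1-triethoxyethane | CCOC(C)(OCC)OCC | starting material
8 | 1-[(1R)-1-(1-ethoxyethenyloxy)ethyl]-3,3-dimethylcyclohex-1-ene | C[C@@H](OC(=C)OCC)C1=CC(C)(C)CCC1 | intermediate
9 | ethyl 2-[(1S,2E)-2-ethylidene-6,6-dimethylcyclohexyl]acetate | CCOC(=O)C[C@@H]1/C(=C/C)CCCC1(C)C | intermediate
10 | 2-[(1S,2E)-2-ethylidene-6,6-dimethylcyclohexyl]ethan-1-ol | OCC[C@@H]1/C(=C/C)CCCC1(C)C | intermediate
11 | (2S,3E)-3-ethylidene-2-(2-iodoethyl)-1,1-dimethylcyclohexane | ICC[C@@H]1/C(=C/C)CCCC1(C)C | intermediate
12 | methyl propanoate | CCC(=O)OC | starting material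
13 | lithium 1-methoxyprop-1-en-1-olate | [Li+].[O-]C(OC)=CC | intermediate
14 | methyl 4-[(1S,2E)-2-ethylidene-6,6-dimethylcyclohexyl]-2-methylbutanoate (both C2 epimers) | COC(=O)C(C)CC[C@@H]1/C(=C/C)CCCC1(C)C | intermediate
15 | 2-{4-[(1S,2E)-2-ethylidene-6,6-dimethylcyclohexyl]butan-2-ylidene}-1,3-dithiane | CC(=C1SCCCS1)CC[C@@H]2/C(=C/C)CCCC2(C)C | intermediate
16 | 2-methoxy-2-[(1R,2R,4aS)-1,2,5,5-tetramethyl-1,2,3,4,4a,5,6,7-octahydronaphthalen-2-yl]-1,3-dithiane | COC1(SCCCS1)[C@]2(C)CC[C@@H]3C(=CCCC3(C)C)[C@H]2C | intermediate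
17 | S-(3-sulfanylpropyl) (1R,2R,4aS)-1,2,5,5-tetramethyl-1,2,3,4,4a,5,6,7-octahydronaphthalene-2-carbothioate | O=C(SCCCS)[C@]1(C)CC[C@@H]2C(=CCCC2(C)C)[C@H]1C | intermediate
18 | [(1R,2R,4aS)-1,2,5,5-tetramethyl-1,2,3,4,4a,5,6,7-octahydronaphthalen-2-yl]methanol | OC[C@]1(C)CC[C@@H]2C(=CCCC2(C)C)[C@H]1C | intermediate
19 | (1R,2R,4aS)-1,2,5,5-tetramethyl-1,2,3,4,4a,5,6,7-octahydronaphthalene-2-carbaldehyde | O=C[C@]1(C)CC[C@@H]2C(=CCCC2(C)C)[C@H]1C | intermediate
20 | (1S,2R,4aS)-2-(2-methoxyethenyl)-1,2,5,5-tetramethyl-1,2,3,4,4a,5,6,7-octahydronaphthalene (E/Z mixture) | COC=C[C@]1(C)CC[C@@H]2C(=CCCC2(C)C)[C@H]1C | intermediate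
21 | (3R)-3-hydroxyoxolan-2-one | O[C@@H]1CCOC1=O | starting material
22 | sodium (2R)-2-hydroxy-4-(phenylselanyl)butanoate | [Na+].[O-]C(=O)[C@H](O)CC[Se]c1ccccc1 | intermediate
23 | methyl (2R)-2-hydroxy-4-(phenylselanyl)butanoate | COC(=O)[C@H](O)CC[Se]c1ccccc1 | intermediate
24 | methyl (2R)-2-hydroxy-4-(phenylseleninyl)butanoate | COC(=O)[C@H](O)CC[Se](=O)c1ccccc1 | intermediate
25 | methyl (2R)-2-hydroxybut-3-enoate | COC(=O)[C@H](O)C=C | intermediate
26 | tert-butyl prop-2-enoate | C=CC(=O)OC(C)(C)C | starting material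
27 | 1-tert-butyl 5-methyl (2E,4R)-4-hydroxypent-2-enedioate | COC(=O)[C@H](O)/C=C/C(=O)OC(C)(C)C | intermediate
28 | 1-tert-butyl 5-methyl (2E,4R)-4-{2-bromo-1-methoxy-2-[(1R,2R,4aS)-1,2,5,5-tetramethyl-1,2,3,4,4a,5,6,7-octahydronaphthalen-2-yl]ethoxy}pent-2-enedioate (mixture at the acetal and bromide carbons) | COC(=O)[C@H](OC(OC)C(Br)[C@]1(C)CC[C@@H]2C(=CCCC2(C)C)[C@H]1C)/C=C/C(=O)OC(C)(C)C | intermediate
29 | methyl (2R,3R)-3-(2-tert-butoxy-2-oxoethyl)-5-methoxy-4-[(1S,2R,4aS)-1,2,5,5-tetramethyl-1,2,3,4,4a,5,6,7-octahydronaphthalen-2-yl]oxolane-2-carboxylate (epimers at C4 and C5) | COC(=O)[C@@H]1OC(OC)C([C@]2(C)CC[C@@H]3C(=CCCC3(C)C)[C@H]2C)[C@H]1CC(=O)OC(C)(C)C | intermediate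
30 | methyl (2R,3R)-3-(2-tert-butoxy-2-oxoethyl)-4-[(1R,2R,4aS)-1,2,5,5-tetramethyl-1,2,3,4,4a,5,6,7-octahydronaphthalen-2-yl]-2,3-dihydrofuran-2-carboxylate | COC(=O)[C@@H]1OC=C([C@]2(C)CC[C@@H]3C(=CCCC3(C)C)[C@H]2C)[C@H]1CC(=O)OC(C)(C)C | intermediate
31 | methyl (1S,5R,6R,8R)-3-oxo-8-[(1S,2R,4aS)-1,2,5,5-tetramethyl-1,2,3,4,4a,5,6,7-octahydronaphthalen-2-yl]-2,7-dioxabicyclo[3.2.1]octane-6-carboxylate | COC(=O)[C@@H]1O[C@H]2OC(=O)C[C@@H]1[C@@H]2[C@]1(C)CC[C@@H]2C(=CCCC2(C)C)[C@H]1C | target

**Step count**

Total steps: 20. Longest linear sequence: 17 (steps 1–13 and 17–20); steps 14–16 make the side fragment 27.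

**Steps most likely to fail**

Step 9. Methanol may capture the radical cation before ring closure, or capture the C8a′ cation in place of proton loss. Proton loss may also go toward C4a′ or C1′ and move the alkene to a tetrasubstituted position, and closure may be slow because a quaternary carbon is joined to a tertiary one. The fallback is an epoxide-initiated cation–olefin cyclisation, which sets out from iodide 11 and comes back at alcohol 18. Iodine–lithium exchange on 11 (t-BuLi, Et2O, −78 °C) and acylation with N-methoxy-N-methylacetamide should give 4-[(1S,2E)-2-ethylidene-6,6-dimethylcyclohexyl]butan-2-one F1. Corey–Chaykovsky methylenation (Me3S+ I−, n-BuLi, THF) should give 2-{2-[(1S,2E)-2-ethylidene-6,6-dimethylcyclohexyl]ethyl}-2-methyloxirane F2 as both epimers. MeAlCl2 in CH2Cl2 at −78 °C should open the oxirane at its tertiary carbon, C1′ of the ethylidene should add through the same chair with the aluminium-bound oxymethyl group equatorial, and loss of a C8′ proton gives 18, so steps 7 to 11 are bypassed.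

Step 20. Protonation may not be reversible enough to select the C8 epimer, closure next to the octalin-bearing carbon may be slow, and the acid may move the C8′ alkene into the ring fusion. The fallback sets out from 29 and comes back at 31 without step 19. The C4 epimers of 29 are separated, and the epimer with the octalin cis to the acetate arm (the product of the chair transition state of step 18) is treated with catalytic TMSOTf in CH2Cl2 at −78 °C. Lewis-acid ionisation of the methyl acetal and capture by the tert-butyl ester with loss of isobutene should give 31 directly. C8 then comes from the radical cyclisation, no enol ether is protonated and no Brønsted acid is present; no compound outside the list is made (F0).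

Step 19. The ring C–O bond may ionise in place of the methoxy group, or the oxocarbenium ion may be captured before the hindered hydrogen is removed. The fallback is the lactol-to-glycal route, which sets out from 29 and comes back at 30. Mild hydrolysis of the methyl acetal (PPTS, acetone/water, 40 °C; the tert-butyl ester is kept) should give methyl (2R,3R)-3-(2-tert-butoxy-2-oxoethyl)-5-hydroxy-4-[(1S,2R,4aS)-1,2,5,5-tetramethyl-1,2,3,4,4a,5,6,7-octahydronaphthalen-2-yl]oxolane-2-carboxylate F3. Mesylation with elimination in the same flask (MsCl, Et3N, CH2Cl2, 0 °C to rt) should give 30.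

**Further compounds**

F1 | step 9 | 4-[(1S,2E)-2-ethylidene-6,6-dimethylcyclohexyl]butan-2-one | CC(=O)CC[C@@H]1/C(=C/C)CCCC1(C)C
F2 | step 9 | 2-{2-[(1S,2E)-2-ethylidene-6,6-dimethylcyclohexyl]ethyl}-2-methyloxirane (both epimers) | CC1(CC[C@@H]2/C(=C/C)CCCC2(C)C)CO1
F0 | step 20 | none | none
F3 | step 19 | methyl (2R,3R)-3-(2-tert-butoxy-2-oxoethyl)-5-hydroxy-4-[(1S,2R,4aS)-1,2,5,5-tetramethyl-1,2,3,4,4a,5,6,7-octahydronaphthalen-2-yl]oxolane-2-carboxylate | COC(=O)[C@@H]1OC(O)C([C@]2(C)CC[C@@H]3C(=CCCC3(C)C)[C@H]2C)[C@H]1CC(=O)OC(C)(C)C
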